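(Its constants stand for no real mixture, and the outcome is calculated.)

I choose the next run.

    starting complex + incoming ligand ⇌ leaving ligand + complex with one exchanged (K1 = 2.2, k1 = 0.64 L mol⁻¹ h⁻¹)
    complex with one exchanged → over-reaction product (k2 = 0.025 h⁻¹)
    complex with one exchanged + incoming ligand ⇌ leaving ligand + complex with two exchanged (K3 = 3.1, k3 = 0.095 L mol⁻¹ h⁻¹)
    complex with two exchanged + incoming ligand ⇌ leaving ligand + complex with three exchanged (K4 = 63, k4 = 0.093 L mol⁻¹ h⁻¹)
    complex with three exchanged + incoming ligand ⇌ leaving ligand + complex with four exchanged (K5 = 2.2, k5 = 0.12 L mol⁻¹ h⁻¹)
    incoming ligand → decomposed reagent (k6 = 0.24 h⁻¹)
    complex with one exchanged ⇌ isomer of the product (K7 = 0.79, k7 = 0.012 h⁻¹)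

common to all: leaving ligand 88.0 mM
- Thursday's: starting complex 44 mM; incoming ligand 79.2 mM; one stirred flow tank at steady state, fed with the mixture as stated, mean residence time 2.5 d
- Saturday's: starting complex 44 mM (fed, over 2.00 d); incoming ligand 79.2 mM; all but starting complex at the start; starting complex goes in evenly over 2.00 d, the run ends at 2.5 d; time 2.5 d
- Monday's: starting complex 44 mM; incoming ligand 79.2 mM (fed, over 2.00 d); a stirred flask in which incoming ligand is dosed at a steady rate over 2.00 d without added volume, worked up at 2.5 d; time 2.5 d
- Friday's: starting complex 44 mM; incoming ligand 79.2 mM; a closed flask charged with all of it at once and left for 2.5 d; time 2.5 d

- the stated concentrations are those of everything mixed, before any reaction; amounts are the same in each set-up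
- the feed brings no volume worth counting
- run time (Saturday's): 2.5 d

1. the set-up with the highest share of complex with one exchanged in all that became complex with one exchanged or complex with two exchanged or complex with three exchanged or complex with four exchanged or isomer of the product or over-reaction product, at the outlet or at the end ("none" if the first two lie within 2 percentage points) (Thursday's / Saturday's / Monday's / Friday's / none)
2. share of complex with one exchanged in all that became complex with one exchanged or complex with two exchanged or complex with three exchanged or complex with four exchanged or isomer of the product or over-reaction product, at the outlet or at the end, Thursday's
3. share of complex with one exchanged in all that became complex with one exchanged or complex with two exchanged or complex with three exchanged or complex with four exchanged or isomer of the product or over-reaction product, at the outlet or at the end, Saturday's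
4. share of complex with one exchanged in all that became complex with one exchanged or complex with two exchanged or complex with three exchanged or complex with four exchanged or isomer of the product or over-reaction product, at the outlet or at the end, Monday's
5. share of complex with one exchanged in all that became complex with one exchanged or complex with two exchanged or complex with three exchanged or complex with four exchanged or isomer of the product or over-reaction product, at the outlet or at the end, Friday's

- I must decide which set-up to repeat, and I reckon with one quantity. Return to starting complex at the charged leaving ligand, over-reaction and forward isomerisation together give a mean time of 16.0 h. This is the drain life, the time a molecule of complex with one exchanged lasts once ligand stops arriving.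

- Decomposition gives the incoming ligand a mean life of 4.17 h, which is shorter than the drain life, so the clock that matters is the wait after the ligand's life ends.

- Friday's flask waits about 55.8 h, or 3.49 drain lives. Its share, the selectivity for complex with one exchanged, should therefore lie above 3.03%. I call this a floor for two reasons: the drain life counts return to starting complex as a loss, although that return takes from the share's top and bottom alike, and I ignore the isomer of the product returning.

- Saturday's flask gets the same clock, because the ligand's life ends well before the dosing does.

- Thursday's tank needs a different count. Return to starting complex removes material from the share's top and bottom alike, so I leave it out. Over-reaction product gathers to 1.50 per complex with one exchanged, and isomer of the product to 0.377, which gives 34.8%.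

- In Monday's flask, complex with one exchanged levels off after about one drain life, and by-products then gather for the rest of the dosing. The short wait after the ligand's last life then trims it, which gives 28.0%.

- I would therefore repeat Thursday's.

- The forecast also names Thursday's, with 34.5% for Thursday's, 11.5% for Saturday's, 30% for Monday's and 10% for Friday's. Its ground is that “The share therefore stays high only where ligand keeps arriving up to late in the run”. My figure for Monday's differs from its figure, and for Friday's I offer a floor where it gives a value.

- The simulation gives 34.5% for Thursday's, 12.4% for Saturday's, 31.4% for Monday's and 10.2% for Friday's, so the best is Thursday's.

- At 2.50 d, Friday's flask makes complex with one exchanged at 0.326 of the rate it uses it up, and holds 1.05% of it beside 1.91% isomer of the product. The same flask read at 10 d has waited a further 11.3 drain lives, yet complex with one exchanged has fallen by a factor of just 12.4, to 0.0849% beside 0.260% isomer of the product, with the share at 0.940%.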